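**Retrosynthetic overview** (germacrane numbering throughout)
1. Ten-membered ring C is closed last. Ring-closing metathesis makes C1=C10 from a prenyl end and a 2-substituted acrylate, and just before it a Mitsunobu reaction puts the angelate on C8 with inversion.
2. The α-methylene lactone and the C8 hydroxyl are released together from a cis-fused tetrahydrofuran–lactone bicycle, by opening the temporary O8–C13 bond and losing HBr.
3. Key disconnection: O–C6 and C11–C7 are made in one flask. An iodomalonate hung on O8 through C13 undergoes iodine-atom-transfer 5-exo cyclisation, and a tert-butyl ester oxygen then displaces the C6 iodide.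
4. Enabling feature: the oxygen on C8 stands next to C7 and 1,3 to C6. The chain O8–C13–C11 therefore closes a five-membered temporary ring B on C7 and holds a carboxyl group over C6, and the trans C6–O/C7–C11 pair maps onto an E C6=C7 olefin.
5. Ring order: rings A (lactone) and B (tetrahydrofuran) form together, B is opened again, ring C comes last. C4 comes from (S)-citronellal and C8 from a catalytic asymmetric allylation.

Key step: step 5

Remark: C8 is built on purpose as the S epimer, because the tether delivers C11 syn to O8 and the esterification then inverts C8. Di-tert-butyl methylidenemalonate is made in step 3 because a steady commercial source is not assumed.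

Step 1
Reactants: 1 (S)-citronellal; 2 (triphenylphosphoranylidene)acetaldehyde
Product: 3 (2E,5S)-5,9-dimethyldeca-2,8-dienal
Conditions: PhMe, 85 °C
Reagents that add atoms: none
Why: Wittig olefination with a formyl-stabilised ylide should give the E-enal (C6=C7), and the C4 stereocentre of citronellal is not touched.

Step 2
Reactants: 3 enal; 4 methyl 2-(bromomethyl)acrylate
Product: 5 methyl (4S,5E,8S)-4-hydroxy-8,12-dimethyl-2-methylidenetrideca-5,11-dienoate (germacrane 4S,8S)
Conditions: CrCl2 (10 mol %), chiral carbazole-bis(oxazoline) ligand (12 mol %), Mn, Cp2ZrCl2, LiCl, THF, 0 °C; aq NaHCO3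
Reagents that add atoms: none
Why: In this catalytic asymmetric Nozaki–Hiyama–Kishi 2-(alkoxycarbonyl)allylation the allylchromium species adds 1,2 to the enal through a closed transition state, the chosen ligand antipode sets the 8S carbinol regardless of the remote C4 centre, and the neutral work-up should keep the γ-hydroxy ester open.

Step 3
Reactants: 6 di-tert-butyl malonate
Product: 7 di-tert-butyl 2-methylidenemalonate
Conditions: (CH2O)n, KOAc, Cu(OAc)2 (cat.), AcOH, 95 °C
Reagents that add atoms: formaldehyde (as paraformaldehyde), C=O
Why: Knoevenagel-type condensation with formaldehyde and loss of water gives the methylidene malonate, which the bulky tert-butyl esters should keep monomeric.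

Step 4
Reactants: 5 allylic alcohol; 7 di-tert-butyl 2-methylidenemalonate
Product: 9 di-tert-butyl 2-iodo-2-({[(4S,5E,8S)-1-methoxy-8,12-dimethyl-2-methylidene-1-oxotrideca-5,11-dien-4-yl]oxy}methyl)malonate, via potassium malonate enolate 8 (not isolated)
Conditions: KN(SiMe3)2 (1.0 equiv), THF, −78 °C; 7 (1.0 equiv); NIS, −78 to −20 °C, dark
Reagents that add atoms: N-iodosuccinimide, O=C1CCC(=O)N1I; potassium bis(trimethylsilyl)amide, C[Si](C)(C)[N-][Si](C)(C)C.[K+] (potassium only in 8)
Why: Oxa-Michael addition of the alkoxide to the doubly activated olefin should outrun attack on the C14 ester at −78 °C, the soft malonate anion is then iodinated at carbon faster than NIS meets any olefin, and C8 is not touched.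

Step 5
Reactants: 9 iodomalonate ether
Product: 11 tert-butyl ester of the cis-fused 3,7-dioxabicyclo[3.3.0]octan-2-one (germacrane 4S,6R,7R,8S,11R; C5 chain and C9 chain both on the convex face; CO2tBu on bridgehead C11), via tetrahydrofuran iodide 10 (not isolated)
Conditions: Et3B (0.3 equiv), air, ClCH2CH2Cl (0.05 M), 25 °C; then solid NaHCO3, 80 °C, same flask
Reagents that add atoms: none
Why: Ethyl radicals from Et3B and O2 abstract iodine from 9, the electrophilic malonyl radical at C11 closes 5-exo-trig on C7 (ring B), and the C6 radical takes iodine from a further molecule of 9, which carries the chain and gives 10. On warming, the tert-butyl ester that lies cis to the side chain displaces iodide 5-exo-tet through its carbonyl oxygen and loses isobutene, which closes lactone ring A and makes the O–C6 bond. The closest known reaction type is the iodine-atom-transfer (Kharasch-type) cyclisation of iodomalonates with thermal lactonisation of the γ-iodo esters. C7 is set by C8 through a chair-like transition state with the C9 chain pseudo-equatorial (C9 and C6 trans on ring B), C11 can only be cis-fused, and C6 is set in the ring closure, because the iodide epimer that places C5 on the convex face should react faster while liberated iodide interconverts the two epimers. Regiochemistry (C11 to C7, O to C6) is secured by the O8–C13–C11 tether, and chemoselectivity over the prenyl and acrylate olefins by proximity and by the very fast iodine transfer from an iodomalonate, which should outrun 6-exo attack of the C6 radical on the prenyl group. The two ester groups are equivalent, so one of them always lies cis to C6 and no stereochemical demand arises at the radical carbon.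

Step 6
Reactants: 11 bicyclic tert-butyl ester
Product: 13 cis-fused tetrahydrofuran–lactone (germacrane 4S,6R,7R,8S,11S), via malonic half acid 12 (not isolated)
Conditions: SiO2, xylenes, 135 °C, BHT
Reagents that add atoms: none
Why: Silica-promoted thermolysis of the tert-butyl ester frees the malonic-type acid, which should decarboxylate at this temperature; protonation of the lactone enol can only give the cis-fused bicycle, and the methyl ester and the olefins are inert.

Step 7
Reactants: 13 tetrahydrofuran–lactone
Product: 15 α-methylene-γ-butyrolactone 8S alcohol (germacrane 4S,6R,7R,8S; trans-6,7-lactone), via bromomethyl lactone borinate 14 (not isolated)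
Conditions: Me2BBr, Et3N (0.2 equiv), CH2Cl2, −78 to 0 °C; then Et3N (3 equiv), 0 °C; aq NaHCO3
Reagents that add atoms: bromodimethylborane, CB(C)Br (its atoms appear only in 14)
Why: In this Lewis-acid ether cleavage the borane binds O8 and bromide attacks the primary C13 rather than the hindered secondary C8, so C8–O is kept with retention; Et3N then removes HBr from the β-bromo lactone (E1cB), and re-closure of the alcohol onto the methylene lactone would be a disfavoured 5-endo-trig process.

Step 8
Reactants: 15 8S alcohol; 16 angelic acid
Product: 17 seco-angelate (germacrane 4S,6R,7S,8R)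
Conditions: PPh3, DIAD (premixed), PhMe, 0 to 25 °C
Reagents that add atoms: none
Why: In the Mitsunobu esterification angelate displaces the oxyphosphonium ion by SN2, which inverts C8 from S to R, and the cold, neutral medium should keep the Z geometry of the angelate.

Step 9
Reactants: 17 seco-angelate
Product: 18 target CNP0510087.1
Conditions: second-generation Hoveyda–Grubbs catalyst (15 mol %, in portions), 1,4-benzoquinone, PhMe (1 mM), 100 °C, Ar sparge
Reagents that add atoms: none
Why: Ring-closing metathesis with loss of isobutene follows the known cross-metathesis of prenyl groups with 2-substituted acrylates; the ten-membered ring should favour the new olefin with C2 and C9 cis (the E-enoate), and the α-methylene lactone should not compete because closure on C11 would give a bridgehead olefin.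

**Compound list**
1 | (S)-citronellal | O=CC[C@@H](C)CCC=C(C)C | starting material
2 | (triphenylphosphoranylidene)acetaldehyde | O=CC=P(c1ccccc1)(c1ccccc1)c1ccccc1 | starting material
3 | (2E,5S)-5,9-dimethyldeca-2,8-dienal | O=C/C=C/C[C@@H](C)CCC=C(C)C | intermediate
4 | methyl 2-(bromomethyl)acrylate | C=C(CBr)C(=O)OC | starting material
5 | methyl (4S,5E,8S)-4-hydroxy-8,12-dimethyl-2-methylidenetrideca-5,11-dienoate | COC(=O)C(=C)C[C@H](O)/C=C/C[C@@H](C)CCC=C(C)C | intermediate
6 | di-tert-butyl malonate | CC(C)(C)OC(=O)CC(=O)OC(C)(C)C | starting material
7 | di-tert-butyl 2-methylidenemalonate | C=C(C(=O)OC(C)(C)C)C(=O)OC(C)(C)C | intermediate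
8 | potassium enolate of the O8-[2,2-bis(tert-butoxycarbonyl)ethyl] ether of 5 | COC(=O)C(=C)C[C@H](OC[C-](C(=O)OC(C)(C)C)C(=O)OC(C)(C)C)/C=C/C[C@@H](C)CCC=C(C)C.[K+] | intermediate
9 | iodomalonate ether of 5 | COC(=O)C(=C)C[C@H](OCC(I)(C(=O)OC(C)(C)C)C(=O)OC(C)(C)C)/C=C/C[C@@H](C)CCC=C(C)C | intermediate
10 | 2,3-trans-tetrahydrofuran-4,4-diester with a C6 iodide (C6 epimers) | COC(=O)C(=C)C[C@@H]1OCC(C(=O)OC(C)(C)C)(C(=O)OC(C)(C)C)[C@H]1C(I)C[C@@H](C)CCC=C(C)C | intermediate
11 | cis-fused tetrahydrofuran–lactone with CO2tBu on C11 | O=C1O[C@H](C[C@@H](C)CCC=C(C)C)[C@H]2[C@H](CC(=C)C(=O)OC)OC[C@@]12C(=O)OC(C)(C)C | intermediate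
12 | corresponding C11 carboxylic acid | O=C1O[C@H](C[C@@H](C)CCC=C(C)C)[C@H]2[C@H](CC(=C)C(=O)OC)OC[C@@]12C(=O)O | intermediate
13 | cis-fused tetrahydrofuran–lactone with H on C11 | O=C1O[C@H](C[C@@H](C)CCC=C(C)C)[C@H]2[C@H](CC(=C)C(=O)OC)OC[C@@H]12 | intermediate
14 | α-(bromomethyl) lactone, O8 dimethylborinate | BrC[C@H]1C(=O)O[C@H](C[C@@H](C)CCC=C(C)C)[C@H]1[C@@H](OB(C)C)CC(=C)C(=O)OC | intermediate
15 | α-methylene lactone, 8S alcohol | C=C1C(=O)O[C@H](C[C@@H](C)CCC=C(C)C)[C@H]1[C@@H](O)CC(=C)C(=O)OC | intermediate
16 | angelic acid, (Z)-2-methylbut-2-enoic acid | C/C=C(/C)C(=O)O | starting material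
17 | seco-angelate, 8R | C=C1C(=O)O[C@H](C[C@@H](C)CCC=C(C)C)[C@H]1[C@H](OC(=O)/C(C)=C\C)CC(=C)C(=O)OC | intermediate
18 | CNP0510087.1 | C=C1C(=O)O[C@@H]2C[C@@H](C)CC/C=C(/C(=O)OC)C[C@@H](OC(=O)/C(C)=C\C)[C@@H]12 | target

Total step count: 9. Longest linear sequence: 8 (steps 1, 2, 4, 5, 6, 7, 8, 9).

**Steps most likely to fail**

Step 9. Both olefin partners are hindered, so initiation may be slow. Oligomerisation and ruthenium-hydride double-bond migration may then win over closure of the medium ring. The fallback sets out from 17. Ozone is titrated onto the only electron-rich olefin and the ozonide is reduced with Me2S, giving the C1 aldehyde F1. Lombardo methylenation (Zn, CH2Br2, TiCl4), which spares esters and lactones, gives the terminal olefin F2. The catalyst can now load on a monosubstituted olefin and close the ring with loss of ethene, which returns to the route at 18.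

Step 8. Displacement at a β-branched carbinol may be sluggish. Elimination toward the conjugated diene ester and phosphine-induced Z to E isomerisation of the angelate may compete. The fallback sets out from 15. Dess–Martin oxidation gives the C8 ketone F3. Corey–Bakshi–Shibata reduction with catecholborane at low temperature follows, with the oxazaborolidine antipode chosen to reinforce hydride attack anti to the larger C6 branch, and gives the 8R alcohol F4. Yamaguchi esterification with the mixed anhydride of 16, run without excess nucleophilic catalyst, then acylates with retention and returns to the route at 17.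

Step 5. Facial selectivity in the 5-exo closure may be only moderate. Hydrogen abstraction by the malonyl radical, or loss of HI from the secondary iodide in place of lactonisation, may erode the cascade. The fallback sets out from enolate 8, which is quenched with NH4Cl instead of NIS to give the C–H malonate ether F5. Oxidative radical cyclisation with Mn(OAc)3·2H2O and Cu(OAc)2 in AcOH generates the same C11 radical from the C–H bond. The C6 radical is then oxidised at copper and captured by the neighbouring ester. This replaces atom transfer and substitution by a radical–polar crossover and returns to the route at 11.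

**Further compounds**
F1 | step 9 | C1 aldehyde from ozonolysis of 17 | C=C1C(=O)O[C@H](C[C@@H](C)CCC=O)[C@H]1[C@H](OC(=O)/C(C)=C\C)CC(=C)C(=O)OC
F2 | step 9 | terminal olefin analogue of 17 | C=C1C(=O)O[C@H](C[C@@H](C)CCC=C)[C@H]1[C@H](OC(=O)/C(C)=C\C)CC(=C)C(=O)OC
F3 | step 8 | C8 ketone | C=C1C(=O)O[C@H](C[C@@H](C)CCC=C(C)C)[C@H]1C(=O)CC(=C)C(=O)OC
F4 | step 8 | 8R alcohol | C=C1C(=O)O[C@H](C[C@@H](C)CCC=C(C)C)[C@H]1[C@H](O)CC(=C)C(=O)OC
F5 | step 5 | C–H malonate ether of 5 | COC(=O)C(=C)C[C@H](OCC(C(=O)OC(C)(C)C)C(=O)OC(C)(C)C)/C=C/C[C@@H](C)CCC=C(C)C
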